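**Assumption:** atoms carry germacrane numbers (ring C1–C10; lactone C11–C13 with C12 the carbonyl; C14 on C10; C15 on C4). TBS = tert-butyldimethylsilyl, PMB = 4-methoxybenzyl. The route is designed on paper and has not been run.

## Retrosynthetic overview

1. Target 29 ⇐ 15-acrylate 28 (Morita–Baylis–Hillman with CH2O) ⇐ 15-alcohol 27 ⇐ PMB ether 26.
2. Ten-membered ring (formed last): C6–C7 bond by closure of the C6 allyl radical of bromide 24 onto the butenolide β-carbon with loss of the C13 acetate. This is the bond, and the 11(13)-ene outcome, of the farnesyl C1→C10 closure to germacrene A; C8 controls C7 (trans fusion).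
3. Butenolide ring (formed first): acylation of the C8–OH of 19 with the C11–C13 acrylic acid 20, then ring-closing metathesis.
4. 19 ⇐ E-selective Horner–Wadsworth–Emmons union of aldehyde 11 with (S)-γ-vinylbutyrolactone 14 (C8 from the L-glutamic-acid-derived lactone 12), then lactone reduction to free C14–OH and C8–OH.
5. 11 ⇐ Johnson–Claisen rearrangement of allylic alcohol 6 (sets the 4,5-alkene) ⇐ 2,3-dibromopropene, PMB alcohol, TBSOCH2CHO.

## Route

Step 1
Reactants: 1 2,3-dibromopropene; 2 4-methoxybenzyl alcohol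
Product: 3 2-bromoallyl 4-methoxybenzyl ether
Conditions: NaH, THF, 0 °C to rt
Reagents that add atoms: none
Why: Williamson ether synthesis in which the alkoxide displaces only the allylic bromide (SN2) while the vinylic bromide survives as the handle for step 2.

Step 2
Reactants: 3 2-bromoallyl 4-methoxybenzyl ether; 4 (tert-butyldimethylsilyloxy)acetaldehyde
Product: 6 racemic 1-(tert-butyldimethylsilyloxy)-3-[(4-methoxybenzyloxy)methyl]but-3-en-2-ol, via vinyllithium 5 (not isolated)
Conditions: t-BuLi (2.1 equiv), Et2O, −78 °C; then 4, −78 °C; H2O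
Reagents that add atoms: none
Why: Bromine–lithium exchange and 1,2-addition of the 2-lithioallyl ether to the aldehyde give the 2-substituted secondary allylic alcohol, whose racemic carbinol centre becomes sp2 in step 3.

Step 3
Reactants: 6 racemic allylic alcohol; 7 triethyl orthoacetate
Product: 10 ethyl (4Z)-6-(tert-butyldimethylsilyloxy)-4-[(4-methoxybenzyloxy)methyl]hex-4-enoate, via mixed orthoester 8 (not isolated), via ketene acetal 9 (not isolated)
Conditions: MeC(OEt)3 (excess), EtCO2H (cat.), 140 °C, EtOH distilled off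
Reagents that add atoms: none
Why: Johnson–Claisen rearrangement through a chair transition state with CH2OTBS equatorial puts C6 trans to the new C3–C2 bond, so the 4,5-alkene forms with CH2OPMB (C15) cis to C6 as the target needs, and C1–C3 are added in the same step.

Step 4
Reactants: 10 ethyl (4Z)-hexenoate
Product: 11 (4Z)-6-(tert-butyldimethylsilyloxy)-4-[(4-methoxybenzyloxy)methyl]hex-4-enal
Conditions: i-Bu2AlH (1.05 equiv), CH2Cl2, −78 °C; aq. KNaC4H4O6
Reagents that add atoms: none
Why: Partial ester reduction with DIBAL: the tetrahedral aluminium hemiacetal is stable at −78 °C and releases the aldehyde only on work-up, leaving silyl and PMB ethers untouched.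

Step 5
Reactants: 12 (S)-5-(hydroxymethyl)dihydrofuran-2(3H)-one
Product: 13 (S)-5-oxotetrahydrofuran-2-carbaldehyde
Conditions: Dess–Martin periodinane, CH2Cl2, 0 °C to rt; used crude at once
Reagents that add atoms: none
Why: Dess–Martin oxidation under near-neutral conditions gives the α-acyloxy aldehyde without epimerising the adjacent centre (future C8, S, from L-glutamic acid).

Step 6
Reactants: 13 (S)-5-oxotetrahydrofuran-2-carbaldehyde
Product: 14 (S)-5-vinyldihydrofuran-2(3H)-one
Conditions: Ph3PCH3Br, KN(SiMe3)2, THF, −78 to 0 °C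
Reagents that add atoms: methyltriphenylphosphonium bromide, C[P+](c1ccccc1)(c1ccccc1)c1ccccc1.[Br-]
Why: Wittig methylenation with the non-stabilised ylide at low temperature is faster than enolisation of the aldehyde or attack on the lactone, so the C8 configuration (S) is retained.

Step 7
Reactants: 14 (S)-5-vinyldihydrofuran-2(3H)-one; 11 (4Z)-hexenal
Product: 17 (3E,5S)-3-{(4Z)-6-(tert-butyldimethylsilyloxy)-4-[(4-methoxybenzyloxy)methyl]hex-4-en-1-ylidene}-5-vinyldihydrofuran-2(3H)-one, via enol phosphate 15 (not isolated), via phosphonate 16 (not isolated)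
Conditions: LiN(i-Pr)2 (1.05 equiv), THF, −78 °C; ClP(O)(OEt)2; LiN(i-Pr)2 (1.1 equiv), −78 to 0 °C; then 11, 0 °C to rt
Reagents that add atoms: none
Why: Horner–Wadsworth–Emmons olefination after a Wiemer-type vinyl phosphate to α-phosphono lactone rearrangement gives mainly the E-alkylidene lactone (carbonyl trans to the chain, hence C9 cis to C2 as in the target), the minor Z isomer being removed by chromatography and the C8 centre staying untouched.

Step 8
Reactants: 17 E-alkylidene lactone
Product: 18 (3S,5E,9Z)-11-(tert-butyldimethylsilyloxy)-5-(hydroxymethyl)-9-[(4-methoxybenzyloxy)methyl]undeca-1,5,9-trien-3-ol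
Conditions: i-Bu2AlH (4 equiv), CH2Cl2, −78 to 0 °C; aq. KNaC4H4O6
Reagents that add atoms: none
Why: Exhaustive DIBAL 1,2-reduction opens the conjugated lactone to the primary allylic alcohol (C14) and the secondary alcohol (C8) without changing alkene geometry or the C8 configuration.

Step 9
Reactants: 18 diol
Product: 19 (3S,5E,9Z)-5-(acetoxymethyl)-11-(tert-butyldimethylsilyloxy)-9-[(4-methoxybenzyloxy)methyl]undeca-1,5,9-trien-3-ol
Conditions: Ac2O (1.05 equiv), 2,4,6-collidine, CH2Cl2, −20 °C
Reagents that add atoms: acetic anhydride, CC(=O)OC(C)=O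
Why: Chemoselective acylation of the unhindered primary allylic alcohol over the secondary alcohol installs the C14 acetate of the target.

Step 10
Reactants: 19 hydroxy acetate; 20 2-(bromomethyl)acrylic acid
Product: 22 (3S,5E,9Z)-5-(acetoxymethyl)-11-(tert-butyldimethylsilyloxy)-9-[(4-methoxybenzyloxy)methyl]undeca-1,5,9-trien-3-yl 2-(acetoxymethyl)acrylate, via bromomethyl acrylate 21 (not isolated)
Conditions: N,N′-diisopropylcarbodiimide, DMAP (cat.), CH2Cl2, 0 °C; then Bu4NOAc, rt
Reagents that add atoms: tetrabutylammonium acetate, CCCC[N+](CCCC)(CCCC)CCCC.CC(=O)[O-]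
Why: Steglich esterification at the C8 oxygen (configuration retained) followed by acetate-for-bromide exchange on the 2-(bromomethyl)acrylate, whose SN2 and SN2′ products are identical, gives a leaving group that silyl radicals do not abstract.

Step 11
Reactants: 22 acrylate ester
Product: 23 (5S)-3-(acetoxymethyl)-5-{(2E,6Z)-2-(acetoxymethyl)-8-(tert-butyldimethylsilyloxy)-6-[(4-methoxybenzyloxy)methyl]octa-2,6-dien-1-yl}furan-2(5H)-one
Conditions: second-generation Grubbs catalyst (H2IMes)(PCy3)Cl2Ru=CHPh (5 mol %), CH2Cl2, 40 °C, 5 mM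
Reagents that add atoms: none
Why: Ring-closing metathesis between the C8 vinyl group and the 1,1-disubstituted acrylate closes the five-membered butenolide with loss of ethene, the trisubstituted chain alkenes being too hindered to compete.

Step 12
Reactants: 23 butenolide silyl ether
Product: 24 (5S)-3-(acetoxymethyl)-5-{(2E,6Z)-2-(acetoxymethyl)-8-bromo-6-[(4-methoxybenzyloxy)methyl]octa-2,6-dien-1-yl}furan-2(5H)-one
Conditions: Ph3PBr2 (1.2 equiv), CH2Cl2, 0 °C to rt
Reagents that add atoms: triphenylphosphine dibromide, BrP(Br)(c1ccccc1)(c1ccccc1)c1ccccc1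
Why: Triphenylphosphine dibromide converts the primary allylic silyl ether directly into the allylic bromide (O-phosphonium formation with loss of silyl bromide, then SN2 by bromide) with retention of the alkene geometry, the PMB ether, acetates and butenolide being inert at this temperature.

Step 13
Reactants: 24 allylic bromide
Product: 26 (1(10)E,4Z,7R,8S)-14-acetoxy-15-(4-methoxybenzyloxy)germacra-1(10),4,11(13)-trien-12,8-olide (C9 cis to C2; C3 trans to C6; trans-fused lactone), via acetoxymethyl lactone 25 (not isolated)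
Conditions: (Me3Si)3SiH (1.3 equiv), Et3B (0.3 equiv), air, benzene, 2 mM, rt, slow addition; then DBU, 0 °C
Reagents that add atoms: none
Why: Proposed new method: the silyl radical abstracts the allylic bromine, the geometry-retaining allyl radical closes 10-exo through its primary terminus C6 on the butenolide β-carbon C7 anti to the C8 substituent (setting 7R and the trans fusion), the α-lactone radical is reduced by the silane and DBU then eliminates acetic acid (E1cB) to reveal the 11(13)-methylene, so the ring closes at the bond that germacrene A synthase makes; the closest known reactions are Pattenden-type allyl-radical macrocyclisations onto enoates, anti-selective Giese additions to 5-substituted butenolides and radical allylations with Morita–Baylis–Hillman acetates.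

Step 14
Reactants: 26 PMB-protected germacranolide
Product: 27 (1(10)E,4Z,7R,8S)-14-acetoxy-15-hydroxygermacra-1(10),4,11(13)-trien-12,8-olide
Conditions: DDQ (1.3 equiv), CH2Cl2/pH 7 buffer (10:1), 0 °C
Reagents that add atoms: none
Why: Oxidative PMB-ether cleavage (hydride abstraction to the oxocarbenium ion, then hydrolysis) frees the C15 alcohol without touching the acetate, the α-methylene lactone or the ring alkenes.

Step 15
Reactants: 27 C15 alcohol
Product: 28 (1(10)E,4Z,7R,8S)-14-acetoxy-15-(acryloyloxy)germacra-1(10),4,11(13)-trien-12,8-olide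
Conditions: acryloyl chloride, Et3N, CH2Cl2, −20 °C
Reagents that add atoms: acryloyl chloride, C=CC(Cl)=O
Why: Simple O-acylation of the primary allylic alcohol at low temperature, which suppresses amine addition to the α-methylene lactone.

Step 16
Reactants: 28 C15 acrylate
Product: 29 CNP0126545.1, (1(10)E,4Z,7R,8S)-14-acetoxy-15-{[2-(hydroxymethyl)acryloyl]oxy}germacra-1(10),4,11(13)-trien-12,8-olide
Conditions: 1,4-diazabicyclo[2.2.2]octane (1 equiv), 37% aq. CH2O, 1,4-dioxane/H2O, rt
Reagents that add atoms: formaldehyde, C=O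
Why: Morita–Baylis–Hillman hydroxymethylation of the acrylate (amine conjugate addition, aldol with formaldehyde, elimination), whereas the α-methylene lactone can only add the amine reversibly because its α-carbon carries no hydrogen for the final elimination.

## Compound list

1 | 2,3-dibromopropene | C=C(Br)CBr | starting material
2 | 4-methoxybenzyl alcohol | COc1ccc(CO)cc1 | starting material
3 | 2-bromoallyl 4-methoxybenzyl ether | C=C(Br)COCc1ccc(OC)cc1 | intermediate
4 | (tert-butyldimethylsilyloxy)acetaldehyde | O=CCO[Si](C)(C)C(C)(C)C | starting material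
5 | [3-(4-methoxybenzyloxy)prop-1-en-2-yl]lithium | [Li]C(=C)COCc1ccc(OC)cc1 | intermediate (not isolated)
6 | racemic 1-(tert-butyldimethylsilyloxy)-3-[(4-methoxybenzyloxy)methyl]but-3-en-2-ol | C=C(COCc1ccc(OC)cc1)C(O)CO[Si](C)(C)C(C)(C)C | intermediate
7 | triethyl orthoacetate | CC(OCC)(OCC)OCC | starting material
8 | mixed orthoester (1,1-diethoxyethyl ether of 6) | CC(OCC)(OCC)OC(CO[Si](C)(C)C(C)(C)C)C(=C)COCc1ccc(OC)cc1 | intermediate (not isolated)
9 | ketene acetal (1-ethoxyvinyl ether of 6) | C=C(OCC)OC(CO[Si](C)(C)C(C)(C)C)C(=C)COCc1ccc(OC)cc1 | intermediate (not isolated)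
10 | ethyl (4Z)-6-(tert-butyldimethylsilyloxy)-4-[(4-methoxybenzyloxy)methyl]hex-4-enoate | CCOC(=O)CC/C(COCc1ccc(OC)cc1)=C/CO[Si](C)(C)C(C)(C)C | intermediate
11 | (4Z)-6-(tert-butyldimethylsilyloxy)-4-[(4-methoxybenzyloxy)methyl]hex-4-enal | O=CCC/C(COCc1ccc(OC)cc1)=C/CO[Si](C)(C)C(C)(C)C | intermediate
12 | (S)-5-(hydroxymethyl)dihydrofuran-2(3H)-one | OC[C@@H]1CCC(=O)O1 | starting material
13 | (S)-5-oxotetrahydrofuran-2-carbaldehyde | O=C[C@@H]1CCC(=O)O1 | intermediate
14 | (S)-5-vinyldihydrofuran-2(3H)-one | C=C[C@@H]1CCC(=O)O1 | intermediate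
15 | diethyl (5S)-5-vinyl-4,5-dihydrofuran-2-yl phosphate | C=C[C@@H]1CC=C(OP(=O)(OCC)OCC)O1 | intermediate (not isolated)
16 | diethyl [(5S)-2-oxo-5-vinyltetrahydrofuran-3-yl]phosphonate (C3 epimers, as lithium salt) | C=C[C@@H]1CC(P(=O)(OCC)OCC)C(=O)O1 | intermediate (not isolated)
17 | (3E,5S)-3-{(4Z)-6-(tert-butyldimethylsilyloxy)-4-[(4-methoxybenzyloxy)methyl]hex-4-en-1-ylidene}-5-vinyldihydrofuran-2(3H)-one | C=C[C@@H]1C/C(=C\CC/C(COCc2ccc(OC)cc2)=C/CO[Si](C)(C)C(C)(C)C)C(=O)O1 | intermediate
18 | (3S,5E,9Z)-11-(tert-butyldimethylsilyloxy)-5-(hydroxymethyl)-9-[(4-methoxybenzyloxy)methyl]undeca-1,5,9-trien-3-ol | C=C[C@@H](O)C/C(CO)=C\CC/C(COCc1ccc(OC)cc1)=C/CO[Si](C)(C)C(C)(C)C | intermediate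
19 | (3S,5E,9Z)-5-(acetoxymethyl)-11-(tert-butyldimethylsilyloxy)-9-[(4-methoxybenzyloxy)methyl]undeca-1,5,9-trien-3-ol | C=C[C@@H](O)C/C(COC(C)=O)=C\CC/C(COCc1ccc(OC)cc1)=C/CO[Si](C)(C)C(C)(C)C | intermediate
20 | 2-(bromomethyl)acrylic acid | C=C(CBr)C(=O)O | starting material
21 | 2-(bromomethyl)acrylate of 19 (ester at the C3 oxygen) | C=C[C@@H](OC(=O)C(=C)CBr)C/C(COC(C)=O)=C\CC/C(COCc1ccc(OC)cc1)=C/CO[Si](C)(C)C(C)(C)C | intermediate (not isolated)
22 | 2-(acetoxymethyl)acrylate of 19 (ester at the C3 oxygen) | C=C[C@@H](OC(=O)C(=C)COC(C)=O)C/C(COC(C)=O)=C\CC/C(COCc1ccc(OC)cc1)=C/CO[Si](C)(C)C(C)(C)C | intermediate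
23 | (5S)-3-(acetoxymethyl)-5-{(2E,6Z)-2-(acetoxymethyl)-8-(tert-butyldimethylsilyloxy)-6-[(4-methoxybenzyloxy)methyl]octa-2,6-dien-1-yl}furan-2(5H)-one | CC(=O)OCC1=C[C@H](C/C(COC(C)=O)=C\CC/C(COCc2ccc(OC)cc2)=C/CO[Si](C)(C)C(C)(C)C)OC1=O | intermediate
24 | (5S)-3-(acetoxymethyl)-5-{(2E,6Z)-2-(acetoxymethyl)-8-bromo-6-[(4-methoxybenzyloxy)methyl]octa-2,6-dien-1-yl}furan-2(5H)-one | CC(=O)OCC1=C[C@H](C/C(COC(C)=O)=C\CC/C(COCc2ccc(OC)cc2)=C/CBr)OC1=O | intermediate
25 | (1(10)E,4Z,7R,8S)-13,14-diacetoxy-15-(4-methoxybenzyloxy)-11,13-dihydrogermacra-1(10),4-dien-12,8-olide (C11 epimers) | COc1ccc(COC/C2=C\C[C@@H]3C(COC(C)=O)C(=O)O[C@H]3C/C(COC(C)=O)=C\CC2)cc1 | intermediate (not isolated)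
26 | (1(10)E,4Z,7R,8S)-14-acetoxy-15-(4-methoxybenzyloxy)germacra-1(10),4,11(13)-trien-12,8-olide | COc1ccc(COC/C2=C\C[C@@H]3C(=C)C(=O)O[C@H]3C/C(COC(C)=O)=C\CC2)cc1 | intermediate
27 | (1(10)E,4Z,7R,8S)-14-acetoxy-15-hydroxygermacra-1(10),4,11(13)-trien-12,8-olide | OC/C1=C\C[C@@H]2C(=C)C(=O)O[C@H]2C/C(COC(C)=O)=C\CC1 | intermediate
28 | (1(10)E,4Z,7R,8S)-14-acetoxy-15-(acryloyloxy)germacra-1(10),4,11(13)-trien-12,8-olide | C=CC(=O)OC/C1=C\C[C@@H]2C(=C)C(=O)O[C@H]2C/C(COC(C)=O)=C\CC1 | intermediate
29 | CNP0126545.1, (1(10)E,4Z,7R,8S)-14-acetoxy-15-{[2-(hydroxymethyl)acryloyl]oxy}germacra-1(10),4,11(13)-trien-12,8-olide | C=C(CO)C(=O)OC/C1=C\C[C@@H]2C(=C)C(=O)O[C@H]2C/C(COC(C)=O)=C\CC1 | target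

## Step count and risk

Total steps: 16. Longest linear sequence: 14 (steps 1–4, then 7–16); the lactone branch (steps 5–6) joins at step 7.

Most likely to fail:

**Step 13 (ten-membered ring closure).** The stabilised allyl radical may add too slowly to the β-substituted butenolide, so that reduction or dimerisation wins. It may also lose its alkene geometry before closing, or give some cis-fused lactone. The fallback closes the carbocycle on an open-chain acceptor and forms the lactone last; it sets out from 19 and returns at 26. Cross-metathesis of 19 with methyl 2-(acetoxymethyl)acrylate (second-generation Hoveyda–Grubbs catalyst (H2IMes)Cl2Ru=CH(2-i-PrOC6H4)) gives open-chain (E)-γ-hydroxy enoate F1, whose ester is trans to C8 and so cannot lactonise. HF·pyridine gives diol F2. CBr4/PPh3 at −40 °C brominates only the primary allylic alcohol and gives bromide F3. The same silane/Et3B closure, now onto the less hindered acyclic enoate, gives macrocyclic hydroxy ester F4. DBU then eliminates acetic acid and lactonises the 8-hydroxy ester, which rejoins the route at 26. In this variant C7 is set only by acyclic 1,3-allylic-strain control, so any C7 epimer would be separated at 26.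

**Step 7 (one-flask phosphonate formation and olefination).** Risks are incomplete phosphate-to-phosphonate rearrangement and an E/Z ratio too low for the C1=C10 geometry. The fallback is an aldol–dehydration sequence from 14 and 11 back to 17. The lithium enolate of 14 (LiN(i-Pr)2, −78 °C) adds to 11 to give β-hydroxy lactone F5. MsCl/Et3N gives mesylate F6, and DBU effects E1cB elimination to the conjugated E-alkylidene lactone 17.

**Step 16 (Morita–Baylis–Hillman end game).** The amine may add to or dimerise the α-methylene lactone, and formaldehyde may over-react. The fallback sets out from 27 and returns at 29, bypassing 28. Alcohol 27 is esterified with 2-{[(tert-butyldimethylsilyl)oxy]methyl}acrylic acid (EDC·HCl, DMAP) to give silyl ether F7, and HF·pyridine then frees the target 29.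

## Further compounds

F1 | step 13 | methyl (2E,4S,6E,10Z)-2,6-bis(acetoxymethyl)-4-hydroxy-10-[(4-methoxybenzyloxy)methyl]-12-(tert-butyldimethylsilyloxy)dodeca-2,6,10-trienoate | COC(=O)/C(COC(C)=O)=C/[C@@H](O)C/C(COC(C)=O)=C\CC/C(COCc1ccc(OC)cc1)=C/CO[Si](C)(C)C(C)(C)C
F2 | step 13 | methyl (2E,4S,6E,10Z)-2,6-bis(acetoxymethyl)-4,12-dihydroxy-10-[(4-methoxybenzyloxy)methyl]dodeca-2,6,10-trienoate | COC(=O)/C(COC(C)=O)=C/[C@@H](O)C/C(COC(C)=O)=C\CC/C(COCc1ccc(OC)cc1)=C/CO
F3 | step 13 | methyl (2E,4S,6E,10Z)-2,6-bis(acetoxymethyl)-12-bromo-4-hydroxy-10-[(4-methoxybenzyloxy)methyl]dodeca-2,6,10-trienoate | COC(=O)/C(COC(C)=O)=C/[C@@H](O)C/C(COC(C)=O)=C\CC/C(COCc1ccc(OC)cc1)=C/CBr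
F4 | step 13 | methyl (1(10)E,4Z,7R,8S)-13,14-diacetoxy-8-hydroxy-15-(4-methoxybenzyloxy)-11,13-dihydrogermacra-1(10),4-dien-12-oate (C11 epimers) | COc1ccc(COC/C2=C\C[C@H](C(COC(C)=O)C(=O)OC)[C@@H](O)C/C(COC(C)=O)=C\CC2)cc1
F5 | step 7 | (5S)-3-{(4Z)-6-(tert-butyldimethylsilyloxy)-1-hydroxy-4-[(4-methoxybenzyloxy)methyl]hex-4-en-1-yl}-5-vinyldihydrofuran-2(3H)-one (diastereomers) | C=C[C@@H]1CC(C(O)CC/C(COCc2ccc(OC)cc2)=C/CO[Si](C)(C)C(C)(C)C)C(=O)O1
F6 | step 7 | methanesulfonate of F5 | C=C[C@@H]1CC(C(OS(C)(=O)=O)CC/C(COCc2ccc(OC)cc2)=C/CO[Si](C)(C)C(C)(C)C)C(=O)O1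
F7 | step 16 | (1(10)E,4Z,7R,8S)-14-acetoxy-15-({2-[(tert-butyldimethylsilyloxy)methyl]acryloyl}oxy)germacra-1(10),4,11(13)-trien-12,8-olide | C=C(CO[Si](C)(C)C(C)(C)C)C(=O)OC/C1=C\C[C@@H]2C(=C)C(=O)O[C@H]2C/C(COC(C)=O)=C\CC1
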